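**Plan**
- Ring numbering: C1 is the ketone carbon, C2 carries the propenyl group, C3 is CH, C4 is the quaternary stereocentre (OMe and arylpropenyl), C5 carries OMe, C6 is CH. The unit C5(OMe)=C6–C1(=O) of the cyclohexa-2,5-dienone is a vinylogous methyl ester: C5 is a methyl ester carbonyl olefinated by a one-carbon ylide C6 that is acylated by C1.
- Retrosynthetic cuts, in order: C5=C6 and C1–C6 (opening the only ring), C2–propenyl, the O–CH3 bond at C4, C3–C4 (alkyne to ketone), the styrene C=C.
- Forward: aldol condensation gives an aryl enone α-keto ester; a propiolate adds to its ketone; O-methylation, syn-hydrostannation and Stille coupling build the open (3Z)-dienoate; the ester is unmasked to the acid chloride; the ring closes last with methylenetriphenylphosphorane as C6.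
- Stereochemistry: C4 is set by ligand-controlled alkynylation of the α-keto ester and is quaternary from then on. The alkene geometries come from the condensation (E), the syn-hydrostannation (3Z) and stereoretentive coupling with (E)-1-bromopropene.

Key step: step 10

Remark: step 4 is written for whichever enantiomer of the amino alcohol ligand delivers the alkynyl group to the ketone face that gives the (R) alcohol 8; the two ligand enantiomers are equally available.

Step 1
Reactants: 1 veratraldehyde; 2 2-oxobutanoic acid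
Product: 3 (E)-4-(3,4-dimethoxyphenyl)-3-methyl-2-oxobut-3-enoic acid
Conditions: KOH (1.5 equiv), MeOH, 0 °C → rt; then aq. HCl
Reagents that add atoms: none
Why: Aldol condensation of the only enolisable position of the keto acid (its CH2) with the non-enolisable aldehyde, followed by dehydration, should give the conjugated enone as the thermodynamically preferred E isomer (aryl trans to the keto carbonyl).

Step 2
Reactants: 3 (E)-4-(3,4-dimethoxyphenyl)-3-methyl-2-oxobut-3-enoic acid
Product: 4 methyl (E)-4-(3,4-dimethoxyphenyl)-3-methyl-2-oxobut-3-enoate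
Conditions: MeOH, H2SO4 (cat.), 50 °C
Reagents that add atoms: methanol, CO
Why: Fischer esterification of the α-keto acid in excess methanol, a routine conversion for 4-aryl-2-oxobut-3-enoic acids that leaves the enone untouched.

Step 3
Reactants: 5 propiolic acid; 6 2-(trimethylsilyl)ethanol
Product: 7 2-(trimethylsilyl)ethyl propiolate
Conditions: DCC, DMAP (cat.), CH2Cl2, −20 → 0 °C
Reagents that add atoms: none
Why: Steglich esterification at low temperature gives a fluoride-labile propiolate, chosen so that the carboxylic acid can later be freed without the acid that the tertiary doubly allylic methyl ether at C4 might not survive.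

Step 4
Reactants: 4 methyl (E)-4-(3,4-dimethoxyphenyl)-3-methyl-2-oxobut-3-enoate; 7 2-(trimethylsilyl)ethyl propiolate
Product: 8 5-methyl 1-[2-(trimethylsilyl)ethyl] (4R)-4-[(E)-1-(3,4-dimethoxyphenyl)prop-1-en-2-yl]-4-hydroxypent-2-ynedioate
Conditions: Zn(OTf)2 (20 mol %), threo-3-(tert-butyldimethylsilyloxy)-2-(dimethylamino)-1-(4-nitrophenyl)propan-1-ol (22 mol %, enantiomer chosen for the required 4R configuration of 8), i-Pr2NEt (30 mol %), toluene, 50 °C
Reagents that add atoms: none
Why: Catalytic asymmetric alkynylzinc addition to an α-keto ester, in which the zinc acetylide of the acidic propiolate adds 1,2 to the ketone (the most electrophilic carbonyl) within the chiral zinc amino alkoxide complex, whose facial bias sets the future C4 as R.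

Step 5
Reactants: 8 5-methyl 1-[2-(trimethylsilyl)ethyl] (4R)-4-[(E)-1-(3,4-dimethoxyphenyl)prop-1-en-2-yl]-4-hydroxypent-2-ynedioate
Product: 9 5-methyl 1-[2-(trimethylsilyl)ethyl] (4R)-4-[(E)-1-(3,4-dimethoxyphenyl)prop-1-en-2-yl]-4-methoxypent-2-ynedioate
Conditions: MeOTf (3 equiv), 2,6-di-tert-butyl-4-methylpyridine (4 equiv), CH2Cl2, rt → 40 °C
Reagents that add atoms: methyl trifluoromethanesulfonate, COS(=O)(=O)C(F)(F)F
Why: O-methylation of a tertiary alcohol with methyl triflate and a hindered pyridine base proceeds without forming an alkoxide, which avoids retro-alkynylation and oxa-Michael addition to the ynoate and leaves the stereocentre untouched.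

Step 6
Reactants: 9 5-methyl 1-[2-(trimethylsilyl)ethyl] (4R)-4-[(E)-1-(3,4-dimethoxyphenyl)prop-1-en-2-yl]-4-methoxypent-2-ynedioate
Product: 10 5-methyl 1-[2-(trimethylsilyl)ethyl] (2E,4S)-4-[(E)-1-(3,4-dimethoxyphenyl)prop-1-en-2-yl]-4-methoxy-2-(tributylstannyl)pent-2-enedioate
Conditions: Bu3SnH (1.2 equiv, slow addition), Pd(PPh3)4 (3 mol %), THF, 0 °C → rt
Reagents that add atoms: tributyltin hydride, CCCC[SnH](CCCC)CCCC
Why: Syn-hydrostannation of an alkynoate catalysed by zerovalent palladium places tin α to the ester and hydrogen on the β carbon (a preference reinforced by the quaternary propargylic carbon), so the ester and C4 end up cis as the later ring closure requires; the descriptor at C4 changes from R to S only because the CIP priorities change, and with the hydroxyl already methylated no butenolide can form.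

Step 7
Reactants: 10 5-methyl 1-[2-(trimethylsilyl)ethyl] (2E,4S)-4-[(E)-1-(3,4-dimethoxyphenyl)prop-1-en-2-yl]-4-methoxy-2-(tributylstannyl)pent-2-enedioate; 11 (E)-1-bromoprop-1-ene
Product: 12 methyl (2S,3Z,5E)-2-[(E)-1-(3,4-dimethoxyphenyl)prop-1-en-2-yl]-2-methoxy-4-{[2-(trimethylsilyl)ethoxy]carbonyl}hepta-3,5-dienoate
Conditions: 11 (3 equiv), Pd(PPh3)4 (10 mol %), CuCl (5 equiv), LiCl (6 equiv), DMSO, 60 °C, sealed tube
Reagents that add atoms: none
Why: Stille coupling with copper chloride assistance, in which tin-to-copper exchange speeds the otherwise slow transfer of the α-stannyl enoate carbon to palladium, joins the two sp2 carbons with retention of geometry in both partners.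

Step 8
Reactants: 12 methyl (2S,3Z,5E)-2-[(E)-1-(3,4-dimethoxyphenyl)prop-1-en-2-yl]-2-methoxy-4-{[2-(trimethylsilyl)ethoxy]carbonyl}hepta-3,5-dienoate
Product: 13 methyl (2S,3Z,5E)-4-carboxy-2-[(E)-1-(3,4-dimethoxyphenyl)prop-1-en-2-yl]-2-methoxyhepta-3,5-dienoate
Conditions: Bu4NF (1.5 equiv), THF, 0 °C → rt; then cold dilute aq. HCl to pH 3
Reagents that add atoms: none
Why: Fluoride-induced fragmentation of the 2-(trimethylsilyl)ethyl ester (attack at silicon, loss of ethene) frees the carboxylate under non-acidic conditions that the hindered methyl ester, the diene and the C4 ether tolerate.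

Step 9
Reactants: 13 methyl (2S,3Z,5E)-4-carboxy-2-[(E)-1-(3,4-dimethoxyphenyl)prop-1-en-2-yl]-2-methoxyhepta-3,5-dienoate
Product: 14 methyl (2S,3Z,5E)-4-(chlorocarbonyl)-2-[(E)-1-(3,4-dimethoxyphenyl)prop-1-en-2-yl]-2-methoxyhepta-3,5-dienoate
Conditions: 1-chloro-N,N,2-trimethylprop-1-en-1-amine (1.0 equiv), CH2Cl2, 0 °C → rt; concentrate, use at once
Reagents that add atoms: 1-chloro-N,N,2-trimethylprop-1-en-1-amine, CC(C)=C(Cl)N(C)C
Why: Acid chloride formation with an α-chloroenamine is neutral and produces no HCl, so neither the acid-sensitive C4 ether nor the alkene geometry is put at risk, and the crude chloride is used directly to forestall cyclisation onto the neighbouring ester.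

Step 10
Reactants: 14 methyl (2S,3Z,5E)-4-(chlorocarbonyl)-2-[(E)-1-(3,4-dimethoxyphenyl)prop-1-en-2-yl]-2-methoxyhepta-3,5-dienoate; 15 methyltriphenylphosphonium bromide
Product: 18 (4S)-4-[(E)-1-(3,4-dimethoxyphenyl)prop-1-en-2-yl]-4,5-dimethoxy-2-[(E)-prop-1-en-1-yl]cyclohexa-2,5-dien-1-one, via methylenetriphenylphosphorane 16 (not isolated), via keto ylide 17 (not isolated)
Conditions: 15 (2.05 equiv), KN(SiMe3)2 (2.0 equiv), THF, 0 °C; add 14 (1.05 equiv), −78 °C → rt; then PhMe, 110 °C
Reagents that add atoms: none
Why: Proposed new method: one equivalent of 16 is C-acylated by the acid chloride of 14 and the second deprotonates the resulting acylphosphonium salt, so the keto-stabilised ylide 17 carries the future C6 on C1. On heating, the ylide carbon adds to the C5 methyl ester carbonyl in a 6-exo-trig closure and the oxaphosphetane collapses with loss of Ph3PO to the C5=C6 enol ether, the ester methoxy group remaining on C5 (intramolecular Wittig olefination of an ester). The closest known reaction types are the acylation of methylenetriphenylphosphorane by acid chlorides and the intramolecular olefination of ester carbonyls by stabilised ylides in tetronate syntheses from α-hydroxy esters and ketenylidenetriphenylphosphorane and in chromone syntheses; a carbocyclic six-membered closure of a keto ylide onto an aliphatic methyl ester is the new element. No stereocentre is created, and the quaternary C4, which bears no hydrogen and takes no part in bond formation, keeps its configuration. The step needs acylation at the acid chloride and not at the ester, which the large difference in electrophilicity and the α-quaternary shielding of the ester secure at −78 °C, and it needs ylide and ester held close together, which the (3Z) double bond secures. The α-methoxy group raises the electrophilicity of the non-enolisable ester, a slight excess of 14 leaves no free 16 to methylenate the product ketone, and irreversible loss of Ph3PO draws any reversible O-attack of the ylide enolate back into the productive path.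

**Compound list**
1 | veratraldehyde (3,4-dimethoxybenzaldehyde) | COc1ccc(C=O)cc1OC | starting material
2 | 2-oxobutanoic acid | CCC(=O)C(=O)O | starting material
3 | (E)-4-(3,4-dimethoxyphenyl)-3-methyl-2-oxobut-3-enoic acid | OC(=O)C(=O)/C(C)=C/c1ccc(OC)c(OC)c1 | intermediate
4 | methyl (E)-4-(3,4-dimethoxyphenyl)-3-methyl-2-oxobut-3-enoate | COC(=O)C(=O)/C(C)=C/c1ccc(OC)c(OC)c1 | intermediate
5 | propiolic acid | C#CC(=O)O | starting material
6 | 2-(trimethylsilyl)ethanol | C[Si](C)(C)CCO | starting material
7 | 2-(trimethylsilyl)ethyl propiolate | C#CC(=O)OCC[Si](C)(C)C | intermediate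
8 | 5-methyl 1-[2-(trimethylsilyl)ethyl] (4R)-4-[(E)-1-(3,4-dimethoxyphenyl)prop-1-en-2-yl]-4-hydroxypent-2-ynedioate | C[Si](C)(C)CCOC(=O)C#C[C@](O)(/C(C)=C/c1ccc(OC)c(OC)c1)C(=O)OC | intermediate
9 | 5-methyl 1-[2-(trimethylsilyl)ethyl] (4R)-4-[(E)-1-(3,4-dimethoxyphenyl)prop-1-en-2-yl]-4-methoxypent-2-ynedioate | C[Si](C)(C)CCOC(=O)C#C[C@](OC)(/C(C)=C/c1ccc(OC)c(OC)c1)C(=O)OC | intermediate
10 | 5-methyl 1-[2-(trimethylsilyl)ethyl] (2E,4S)-4-[(E)-1-(3,4-dimethoxyphenyl)prop-1-en-2-yl]-4-methoxy-2-(tributylstannyl)pent-2-enedioate | CCCC[Sn](CCCC)(CCCC)/C(C(=O)OCC[Si](C)(C)C)=C/[C@](OC)(/C(C)=C/c1ccc(OC)c(OC)c1)C(=O)OC | intermediate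
11 | (E)-1-bromoprop-1-ene | C/C=C/Br | starting material
12 | methyl (2S,3Z,5E)-2-[(E)-1-(3,4-dimethoxyphenyl)prop-1-en-2-yl]-2-methoxy-4-{[2-(trimethylsilyl)ethoxy]carbonyl}hepta-3,5-dienoate | C/C=C/C(C(=O)OCC[Si](C)(C)C)=C/[C@](OC)(/C(C)=C/c1ccc(OC)c(OC)c1)C(=O)OC | intermediate
13 | methyl (2S,3Z,5E)-4-carboxy-2-[(E)-1-(3,4-dimethoxyphenyl)prop-1-en-2-yl]-2-methoxyhepta-3,5-dienoate | C/C=C/C(C(=O)O)=C/[C@](OC)(/C(C)=C/c1ccc(OC)c(OC)c1)C(=O)OC | intermediate
14 | methyl (2S,3Z,5E)-4-(chlorocarbonyl)-2-[(E)-1-(3,4-dimethoxyphenyl)prop-1-en-2-yl]-2-methoxyhepta-3,5-dienoate | C/C=C/C(C(Cl)=O)=C/[C@](OC)(/C(C)=C/c1ccc(OC)c(OC)c1)C(=O)OC | intermediate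
15 | methyltriphenylphosphonium bromide | C[P+](c1ccccc1)(c1ccccc1)c1ccccc1.[Br-] | starting material
16 | methylenetriphenylphosphorane | C=P(c1ccccc1)(c1ccccc1)c1ccccc1 | intermediate
17 | methyl (2S,3Z,5E)-2-[(E)-1-(3,4-dimethoxyphenyl)prop-1-en-2-yl]-2-methoxy-4-[2-(triphenyl-λ5-phosphanylidene)acetyl]hepta-3,5-dienoate (keto ylide) | C/C=C/C(C(=O)C=P(c1ccccc1)(c1ccccc1)c1ccccc1)=C/[C@](OC)(/C(C)=C/c1ccc(OC)c(OC)c1)C(=O)OC | intermediate
18 | (4S)-4-[(E)-1-(3,4-dimethoxyphenyl)prop-1-en-2-yl]-4,5-dimethoxy-2-[(E)-prop-1-en-1-yl]cyclohexa-2,5-dien-1-one | C/C=C/C1=C[C@](OC)(/C(C)=C/c2ccc(OC)c(OC)c2)C(OC)=CC1=O | target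

**Step count**
Total: 10 steps. Longest linear sequence: 9 steps (steps 1, 2 and 4 to 10; step 3 prepares the alkyne partner).

**Steps most likely to fail**

Step 10. The stabilised ylide may fail to add to the hindered ester carbonyl before it decomposes thermally, or the chloride may cyclise onto the ester before it is acylated. The fallback closes the ring by Claisen condensation and sets out from 14. Me2CuLi in THF at −78 °C should convert the acid chloride into the methyl ketone methyl (2S,3Z,5E)-4-acetyl-2-[(E)-1-(3,4-dimethoxyphenyl)prop-1-en-2-yl]-2-methoxyhepta-3,5-dienoate F1. LiN(SiMe3)2 (2 equiv) in THF at −78 → 0 °C should then cyclise the only possible enolate onto the methyl ester to give (4S)-4-[(E)-1-(3,4-dimethoxyphenyl)prop-1-en-2-yl]-4-methoxy-6-[(E)-prop-1-en-1-yl]cyclohex-5-ene-1,3-dione F2. O-methylation of F2 with Me3SiCHN2 in toluene/MeOH returns to the route at 18. In this variant the site of O-methylation is no longer fixed by construction, so the wanted enol ether has to be separated chromatographically from the one methylated at the other oxygen.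

Step 4. Amine-induced oligomerisation of the propiolate may limit conversion, and facial discrimination at the hindered, conjugated ketone may be weak. The fallback replaces catalysis by resolution and sets out from 4 and 7. Deprotonation of 7 with LiN(SiMe3)2 in THF at −78 °C and addition of 4 should give the racemic alcohol 5-methyl 1-[2-(trimethylsilyl)ethyl] (4RS)-4-[(E)-1-(3,4-dimethoxyphenyl)prop-1-en-2-yl]-4-hydroxypent-2-ynedioate F3. Preparative chromatography on an amylose tris(3,5-dimethylphenylcarbamate) stationary phase then delivers the R enantiomer, which is 8.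

Step 7. Slow transfer of the α-stannyl enoate carbon may allow protodestannylation, homocoupling or cycloaddition of the product diene to compete. The fallback reverses the polarity of the coupling and sets out from 10. Iododestannylation with I2 (1.0 equiv) in CH2Cl2 at 0 °C should give, with retention, 5-methyl 1-[2-(trimethylsilyl)ethyl] (2E,4S)-4-[(E)-1-(3,4-dimethoxyphenyl)prop-1-en-2-yl]-2-iodo-4-methoxypent-2-enedioate F4. Suzuki–Miyaura coupling of F4 with (E)-prop-1-en-1-ylboronic acid pinacol ester (Pd(dppf)Cl2, K3PO4, THF/H2O, 40 °C) returns to the route at 12.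

**Further compounds**
F1 | step 10 | methyl (2S,3Z,5E)-4-acetyl-2-[(E)-1-(3,4-dimethoxyphenyl)prop-1-en-2-yl]-2-methoxyhepta-3,5-dienoate | C/C=C/C(C(C)=O)=C/[C@](OC)(/C(C)=C/c1ccc(OC)c(OC)c1)C(=O)OC
F2 | step 10 | (4S)-4-[(E)-1-(3,4-dimethoxyphenyl)prop-1-en-2-yl]-4-methoxy-6-[(E)-prop-1-en-1-yl]cyclohex-5-ene-1,3-dione | C/C=C/C1=C[C@](OC)(/C(C)=C/c2ccc(OC)c(OC)c2)C(=O)CC1=O
F3 | step 4 | 5-methyl 1-[2-(trimethylsilyl)ethyl] (4RS)-4-[(E)-1-(3,4-dimethoxyphenyl)prop-1-en-2-yl]-4-hydroxypent-2-ynedioate (racemate) | C[Si](C)(C)CCOC(=O)C#CC(O)(/C(C)=C/c1ccc(OC)c(OC)c1)C(=O)OC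
F4 | step 7 | 5-methyl 1-[2-(trimethylsilyl)ethyl] (2E,4S)-4-[(E)-1-(3,4-dimethoxyphenyl)prop-1-en-2-yl]-2-iodo-4-methoxypent-2-enedioate | I/C(C(=O)OCC[Si](C)(C)C)=C/[C@](OC)(/C(C)=C/c1ccc(OC)c(OC)c1)C(=O)OC
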